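Atom numbering used throughout: decalin carbons C1–C10 (ring A = C1–C5 and C10, ring B = C5–C10), C11 = benzylic CH2 on C9, C18 = methyl on C4, C19–C22 = the chain C4–CH2–CH2–CH=C(CH3)2 (C20 is the malonate carbon in the early intermediates). α is the face of H5, β the face of the C10 methyl; the same atom numbers are used for all intermediates.

## Analysis of the target

Jaspic acid (26) is a meroterpenoid built on a trans-fused octalin: ring A is saturated and ring B carries the C7=C8 alkene with a methyl group on C8. The stereocentres C4, C5, C10 and C9 are contiguous and two of them (C4, C10) are quaternary. H5 is α and the C10 methyl β (trans fusion); the 3-carboxy-6-hydroxybenzyl group on C9 is β and equatorial (H9 α). At C4 the 4-methylpent-3-enyl chain is β and axial, syn to the C10 methyl, and the methyl C18 is α. Two trisubstituted alkenes and a free phenol ortho to the benzylic carbon make the compound sensitive to protic and Lewis acids (cation–olefin reactions, chromane formation at C8), so late steps must be neutral or basic. The hard point is C4: a methyl group and a CH2R chain of nearly equal size sit on one quaternary carbon, with the larger one in the more crowded axial position, so facial discrimination at a planar C4 cannot be relied on and the configuration has to come from a stereospecific event. The strategy rests on ring B: C5–C10 with the C8 methyl, the C7=C8 alkene, the C9 oxygen and the C5 stereocentre are the ring of (R)-carvone (1), whose isopropenyl carbon is C4, with its methyl as C18 and its methylene as C19. A cyclopropane-1,1-diester built on that alkene stores the configuration of C4 and carries C19 and C20.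

## Retrosynthetic reasoning

26 from 25. The phenol and the acid are unmasked last from methyl ether methyl ester 25. Both methyl groups can be removed by one nucleophilic dealkylation, so no acid meets the alkenes or the phenol.

25 from 22 and 23. The C11–aryl bond is cut because it separates a commercial aryl bromide (23) from the terpenoid diene 22 and turns the C9 stereocentre into a question of alkene face. Forward, a borane must add to the exocyclic C9=C11 alkene from the α face to give 24, which is then cross-coupled. Cutting C9–C11 instead would require alkylation of a hindered C9 nucleophile next to quaternary C10.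

22 from 21. C11 is removed by a carbonyl methylenation transform. The C9 ketone of 21 is the original carvone carbonyl, carried through the whole route without protection.

21 from 18 through 20 and 19. The C21=C22 alkene is cut by a Wittig transform to aldehyde 20. Aldehyde 20 is reached from ester 18 by full reduction to diol 19 and reoxidation, because a partial ester reduction is not possible beside the C9 ketone.

18 from 14 through 15, 16 and 17. The C2 oxygen, left over from the nucleophile of the ring closure, is removed through tosylhydrazone 16 and its borane adduct 17. This is done before the side-chain alkene exists and while C2 is the only unhindered saturated ketone. One ester carbon of malonate 14 is excised by dealkoxycarbonylation to give 15.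

14 from 12 (key disconnection). The C3–C4 bond is cut. This reveals an enol silane (C3 nucleophile) and a cyclopropane-1,1-diester whose C4–C20 bond is the leaving bond. The cut is made here because it lets C4 be formed by substitution with inversion, independent of the size of its substituents, while C5 and C10 already fix the trans fusion. Forward, the closure must be a stereospecific 6-ring alkylation; silyl ketene acetal 13 is its primary product.

12 from 7 and 9. The enol silane comes from methyl ketone 10 through its kinetic enolate 11. The cyclopropane of 10 is cut at C4–C20 and C19–C20 to the isopropenyl group of 7 and the malonyl carbene equivalent 9, itself made from 8.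

7 from 1 and 4. The acetonyl arm of 7 is a hydrated propargyl group (6). Quaternary C10 arises from two successive α′-alkylations of 1 through enolates 2 and 5. Methyl goes in first and the propargyl unit (4) second, so that the second group enters anti to the isopropenyl group and C1 is trans to C4 on ring B.

## Alternatives that were turned down

Alternative 1: intramolecular Diels–Alder reaction. Disconnection of C3–C4 and C5–C10 leads to the open-chain (E)-enal/(E)-diene A1, which already carries the arene, a C8 ketal and the C9 stereocentre; heating or Lewis acid would give the trans-fused 4α-formyl octalin A2.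
- For: both rings, both quaternary centres and the C4/C5/C10 relationship are formed in one step. The C4 problem is solved by alkene geometry, since formyl and chain are fixed by the (E)-enal. On bonds and rings per step it is stronger than the chosen key step.
- Against: the diene terminus C10 is 1,1-disubstituted, so one substituent is always cis and destabilises the s-cis diene, and the dienophile is a trisubstituted enal; two bonds to fully substituted carbons must form. The trans/cis fusion and the relay of absolute configuration from the single C9 stereocentre are not secured by any strong element. A1 needs a long linear synthesis with two defined alkene geometries and a stereocentre. After the cycloaddition the formyl group must be reduced to methyl, the C1=C2 alkene hydrogenated beside the side-chain alkene, and the C8 methyl and C7=C8 alkene built next to an epimerisable C9.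
- Comparison: the chosen route gives up the two-ring key step but takes ring B, C5, the C8 methyl and the alkene from 1 in finished form and reaches its key precursor in six operations.

Alternative 2: quinone Diels–Alder reaction. Disconnection of C1–C10 and C4–C5 gives quinone A3 and (Z)-triene A4; a chiral Lewis acid would promote the endo addition to the cis-fused ene-dione A5.
- For: it is convergent, both partners are simple, the absolute configuration comes from a catalyst, and C4, C5 and C10 are set together. In convergence and in steps to a bicyclic core it is stronger than the chosen route.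
- Against: A4 carries a cis substituent at the reacting diene terminus, which makes the s-cis conformer scarce and the cycloaddition slow. Lewis-acid forcing endangers the (Z)-geometry and the side-chain alkene. A5 is cis-fused and needs epimerisation at C5 with an uncertain equilibrium. The C6 carbonyl must then be removed from an ene-dione while the C9 carbonyl and the C7=C8 alkene survive, and the C2=C3 alkene must be hydrogenated selectively.
- Comparison: these corrections cost about what the chosen route spends after its key step. The chosen route has the trans fusion and the correct oxidation pattern of ring B from the start and no carbonyl differentiation problem in ring B.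

Alternative 3: epoxide-initiated bicyclisation. Disconnection of C4–C5 and C9–C10 gives the (Z)-epoxy polyene A6; MeAlCl2 would open the epoxide at C4 with inversion and close both rings to the 3β-hydroxy compound A7.
- For: it is the most direct route on paper. The reaction type is established, both rings and all four ring stereocentres form at once, the arene is in place, and C4 is set by the same logic of inversion at a three-membered ring, with known chemistry. On precedent and on steps after the key step it is stronger than the chosen strategy.
- Against: A6 needs one (Z)-trisubstituted alkene among (E)-alkenes and an epoxide at one of four trisubstituted alkenes, which forces a fragment-based and long assembly. Termination by loss of H7 competes with loss from the C8 methyl and from C9 and with capture of the C8 cation by the electron-rich arene. The 3-hydroxyl must then be removed.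
- Comparison: the chosen route has no termination ambiguity, because the C7=C8 alkene and the C8 methyl come from 1, and it needs no geometry-defined polyene. The price is an unproven key step and a longer end game.

Key step: step 7

Assumption: the face selectivity of carbene transfer to the isopropenyl group (step 5) cannot be predicted; the route assumes that the two C4 epimers of the cyclopropane are separable by chromatography and continues with the epimer drawn as 10.

## Route

Step 1
Reactants: 1 (R)-(−)-carvone
Product: 3 (5R)-2,6-dimethyl-5-(prop-1-en-2-yl)cyclohex-2-en-1-one (6-methylcarvone; both C6 epimers), via lithium dienolate of carvone 2 (not isolated)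
Conditions: LiN(i-Pr)2, THF, −78 °C; MeI, −78 to 0 °C
Reagents that add atoms: iodomethane, CI
Why: Kinetic deprotonation at the α′ carbon (the later C10) gives the cross-conjugated dienolate 2, which is C-methylated; the new centre is formed as a mixture, which does not matter because it is planarised again in step 2.

Step 2
Reactants: 3 6-methylcarvone; 4 propargyl bromide
Product: 6 (5S,6S)-2,6-dimethyl-5-(prop-1-en-2-yl)-6-(prop-2-yn-1-yl)cyclohex-2-en-1-one (propargyl trans to isopropenyl), via lithium dienolate 5 (not isolated)
Conditions: LiN(i-Pr)2, THF, −78 to 0 °C; then 4, DMPU, −78 °C to rt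
Reagents that add atoms: none
Why: Enolate alkylation; both epimers of 3 give the same tetrasubstituted dienolate 5, in which the isopropenyl group turns pseudo-axial to avoid 1,2-allylic strain with the enolate methyl and shields one face, so the propargyl group should enter trans to it. This sets quaternary C10 with the C1 arm anti to the future C4.

Step 3
Reactants: 6 propargyl enone
Product: 7 (5S,6S)-2,6-dimethyl-6-(2-oxopropyl)-5-(prop-1-en-2-yl)cyclohex-2-en-1-one
Conditions: Ph3PAuNTf2 (2 mol %), H2O, 1,4-dioxane, 60 °C
Reagents that add atoms: water, O
Why: Markovnikov hydration of the terminal alkyne under π-activation by monovalent gold gives the methyl ketone; the 1,1-disubstituted alkene and the enone are not attacked, and participation of the C9 carbonyl can only direct water to the internal alkyne carbon.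

Step 4
Reactants: 8 dimethyl malonate
Product: 9 dimethyl 2-diazomalonate
Conditions: 4-AcNHC6H4SO2N3, Et3N, MeCN, 0 °C to rt
Reagents that add atoms: 4-acetamidobenzenesulfonyl azide, CC(=O)Nc1ccc(cc1)S(=O)(=O)N=[N+]=[N-]
Why: Regitz diazo transfer from the sulfonyl azide to the malonate anion.

Step 5
Reactants: 7 methyl ketone; 9 dimethyl 2-diazomalonate
Product: 10 dimethyl (2S)-2-[(1S,2S)-2,4-dimethyl-3-oxo-2-(2-oxopropyl)cyclohex-4-en-1-yl]-2-methylcyclopropane-1,1-dicarboxylate
Conditions: Rh2(esp)2 (1 mol %), CH2Cl2, 0 °C to rt, slow addition of 9; chromatographic separation of the C4 epimers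
Reagents that add atoms: none
Why: Dirhodium-carbenoid cyclopropanation; the electrophilic malonyl carbenoid adds to the electron-rich 1,1-disubstituted alkene and leaves the electron-poor enone alkene alone. C4 is created by the choice of alkene face, for which the substrate offers no reliable bias, so both epimers are expected and the (2S)-cyclopropane 10 is taken on after separation.

Step 6
Reactants: 10 cyclopropane diester methyl ketone
Product: 12 dimethyl (2S)-2-{(1S,2S)-2,4-dimethyl-3-oxo-2-[2-(trimethylsilyloxy)prop-2-en-1-yl]cyclohex-4-en-1-yl}-2-methylcyclopropane-1,1-dicarboxylate, via lithium enolate 11 (not isolated)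
Conditions: LiN(i-Pr)2, THF, −78 °C; Me3SiCl, Et3N, −78 to 0 °C; non-aqueous work-up
Reagents that add atoms: chlorotrimethylsilane, C[Si](C)(C)Cl
Why: Kinetic enolisation of the methyl ketone at the unhindered methyl (C3) rather than at the neopentyl C1 methylene, with O-silylation of enolate 11; the diester has no acidic hydrogen and the C9 ketone has none at C10.

Step 7
Reactants: 12 cyclopropane diester enol silane
Product: 14 dimethyl 2-[(4α,8,10β-trimethyl-2,9-dioxo-5αH-decal-7-en-4β-yl)methyl]malonate (trans-fused), via silyl ketene acetal 13 (not isolated)
Conditions: Sc(OTf)3 (20 mol %), 2,6-di-tert-butyl-4-methylpyridine (20 mol %), 4 Å MS, CH2Cl2, −20 °C to rt; aq. NH4Cl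
Reagents that add atoms: none
Why: Proposed new method: Sc(OTf)3 chelates the geminal diester and polarises the C4–C20 bond; the enol silane carbon C3, held by the C1–C10–C5 tether, attacks C4 from the side opposite C20 as that bond breaks, and the scandium malonate/silyloxocarbenium pair collapses by silyl transfer to ketene acetal 13, which work-up hydrolyses to 14. The closest known reaction type is the Lewis-acid-catalysed opening of 2-aryl- and 2-vinylcyclopropane-1,1-diesters by enol silanes and other π-nucleophiles, which goes with inversion at the donor carbon; here the donor carbon carries only two alkyl groups and the nucleophile is tethered, and neither has been shown. Ring A closes in a 6-(enolendo)-exo-tet mode, a favoured closure in which C3, C4 and C20 can become collinear. The new stereocentre C4 is controlled only by the configuration of the cyclopropane carbon, because substitution occurs with inversion: the ring methylene C19 becomes the β-axial substituent and C18 the α one, whatever their sizes. C5 and C10 are fixed beforehand and enforce the trans fusion through a chair transition state with the C4 and C1 arms equatorial on ring B. The step needs substitution inside a contact zwitterion rather than at a free C4 cation, attack at C4 rather than at C19, and C–C bond formation ahead of desilylation. The tertiary C4 takes the positive charge, the departing malonate stays attached through C19 and shields the face it leaves, attack at C19 would need a seven-membered ring, and the hindered base removes adventitious acid. The C9 enone should remain a spectator, since it is a poor acceptor and closure of C3 onto it would be a disfavoured 5-(enolendo)-exo-trig process.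

Step 8
Reactants: 14 malonate dione
Product: 15 methyl 3-(4α,8,10β-trimethyl-2,9-dioxo-5αH-decal-7-en-4β-yl)propanoate
Conditions: LiCl, H2O, DMSO, 150 °C
Reagents that add atoms: none
Why: Krapcho dealkoxycarbonylation: chloride dealkylates one ester methyl, the carboxylate loses CO2 and the enolate is protonated; the ketones are unaffected and no stereocentre is touched.

Step 9
Reactants: 15 keto ester dione
Product: 16 methyl 3-[4α,8,10β-trimethyl-9-oxo-2-(tosylhydrazono)-5αH-decal-7-en-4β-yl]propanoate
Conditions: TsNHNH2, MeOH, 40 °C
Reagents that add atoms: 4-methylbenzenesulfonohydrazide, Cc1ccc(cc1)S(=O)(=O)NN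
Why: Hydrazone formation at the saturated C2 ketone; the C9 carbonyl is conjugated and flanked by quaternary C10 and the C8 methyl, so it should not condense.

Step 10
Reactants: 16 tosylhydrazone
Product: 18 methyl 3-(4α,8,10β-trimethyl-9-oxo-5αH-decal-7-en-4β-yl)propanoate, via N-boryl tosylhydrazine 17 (not isolated)
Conditions: catecholborane, CHCl3, 0 °C; then NaOAc·3H2O, 60 °C
Reagents that add atoms: none
Why: Caglioti-type reduction: the borane delivers hydride to the C=N carbon to give 17, acetate then triggers loss of sulfinate to a diazene that extrudes N2 and leaves the C2 methylene. The hindered enone reacts far more slowly with the borane and the ester not at all.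

Step 11
Reactants: 18 keto ester
Product: 19 4β-(3-hydroxypropyl)-4α,8,10β-trimethyl-5αH-decal-7-en-9-ol (C9 carbinol epimers)
Conditions: i-Bu2AlH (excess), CH2Cl2, −78 to 0 °C; aq. potassium sodium tartrate
Reagents that add atoms: none
Why: Exhaustive hydride reduction, ester to primary alcohol and enone to allylic alcohol by 1,2-addition; the configuration of the carbinol centre is irrelevant because it is reoxidised in step 12. The detour is used because the ester cannot be reduced to the aldehyde beside the C9 ketone.

Step 12
Reactants: 19 diol
Product: 20 3-(4α,8,10β-trimethyl-9-oxo-5αH-decal-7-en-4β-yl)propanal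
Conditions: Dess–Martin periodinane, NaHCO3, CH2Cl2, 0 °C to rt
Reagents that add atoms: none
Why: Dess–Martin oxidation of both alcohols under buffered conditions, primary to aldehyde and allylic to enone; neither carbonyl has an epimerisable neighbour.

Step 13
Reactants: 20 keto aldehyde
Product: 21 4α,8,10β-trimethyl-4β-(4-methylpent-3-en-1-yl)-5αH-decal-7-en-9-one
Conditions: i-PrPPh3I, n-BuLi, THF, 0 °C; then 20, −78 °C to rt
Reagents that add atoms: isopropyltriphenylphosphonium iodide, CC(C)[P+](c1ccccc1)(c1ccccc1)c1ccccc1.[I-]
Why: Wittig olefination with the non-stabilised isopropylidene ylide, which reacts with the unhindered aldehyde at low temperature and not with the hindered conjugated ketone; the new alkene has two identical methyl groups, so no geometry arises.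

Step 14
Reactants: 21 enone
Product: 22 4α,8,10β-trimethyl-9-methylidene-4β-(4-methylpent-3-en-1-yl)-5αH-decal-7-ene
Conditions: Cp2TiMe2, toluene, 70 °C, dark
Reagents that add atoms: dimethyltitanocene, C[Ti](C)(C1C=CC=C1)C1C=CC=C1
Why: Carbonyl methylenation by the titanium methylidene formed thermally from Cp2TiMe2 (a titanium-based Wittig-type olefination); the reagent is non-basic, so the hindered, γ-enolisable enone should give the 1,3-diene without deconjugation.

Step 15
Reactants: 22 diene; 23 methyl 3-bromo-4-methoxybenzoate
Product: 25 methyl 4-methoxy-3-{[4α,8,10β-trimethyl-4β-(4-methylpent-3-en-1-yl)-5αH,9αH-decal-7-en-9β-yl]methyl}benzoate, via B-alkyl-9-BBN 24 (not isolated)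
Conditions: 9-BBN, THF, 0 to 60 °C; then 23, Pd(dppf)Cl2 (5 mol %), aq. K3PO4, DMF, 60 °C
Reagents that add atoms: none
Why: Hydroboration then B-alkyl Suzuki–Miyaura coupling: the borane adds to the terminal alkene of the diene with boron on C11 and hydrogen on C9, from the α face opposite the axial C10 methyl. This sets H9 α and the C11 arm β-equatorial, while the trisubstituted alkenes react far more slowly. The primary alkylborane 24 is then coupled with 23 by zerovalent palladium formed from Pd(dppf)Cl2.

Step 16
Reactants: 25 methyl ether methyl ester
Product: 26 jaspic acid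
Conditions: NaSEt, DMF, 130 °C; then cold 1 M HCl
Reagents that add atoms: none
Why: Nucleophilic demethylation: ethanethiolate cleaves the aryl methyl ether and the methyl ester by SN2 attack at the methyl groups; the medium is never strongly acidic, so the alkenes and the new phenol cannot enter cationic cyclisation and no stereocentre is affected.

## Compound list

1 | (R)-(−)-carvone | CC1=CC[C@H](CC1=O)C(C)=C | starting material
2 | lithium (3R)-6-methyl-3-(prop-1-en-2-yl)cyclohexa-1,5-dien-1-olate (not isolated) | [Li]OC1=C[C@H](C(C)=C)CC=C1C | intermediate
3 | (5R)-2,6-dimethyl-5-(prop-1-en-2-yl)cyclohex-2-en-1-one, C6 epimers | CC1=CC[C@H](C(C)C1=O)C(C)=C | intermediate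
4 | propargyl bromide | C#CCBr | starting material
5 | lithium (3S)-2,6-dimethyl-3-(prop-1-en-2-yl)cyclohexa-1,5-dien-1-olate (not isolated) | [Li]OC1=C(C)[C@H](C(C)=C)CC=C1C | intermediate
6 | (5S,6S)-2,6-dimethyl-5-(prop-1-en-2-yl)-6-(prop-2-yn-1-yl)cyclohex-2-en-1-one | C#CC[C@]1(C)C(=O)C(C)=CC[C@H]1C(C)=C | intermediate
7 | (5S,6S)-2,6-dimethyl-6-(2-oxopropyl)-5-(prop-1-en-2-yl)cyclohex-2-en-1-one | CC(=O)C[C@]1(C)C(=O)C(C)=CC[C@H]1C(C)=C | intermediate
8 | dimethyl malonate | COC(=O)CC(=O)OC | starting material
9 | dimethyl 2-diazomalonate | COC(=O)C(=[N+]=[N-])C(=O)OC | intermediate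
10 | dimethyl (2S)-2-[(1S,2S)-2,4-dimethyl-3-oxo-2-(2-oxopropyl)cyclohex-4-en-1-yl]-2-methylcyclopropane-1,1-dicarboxylate | CC(=O)C[C@]1(C)C(=O)C(C)=CC[C@H]1[C@]2(C)CC2(C(=O)OC)C(=O)OC | intermediate
11 | lithium enolate of 10 at the terminal methyl, C2(OLi)=C3 (not isolated) | [Li]OC(=C)C[C@]1(C)C(=O)C(C)=CC[C@H]1[C@]2(C)CC2(C(=O)OC)C(=O)OC | intermediate
12 | dimethyl (2S)-2-{(1S,2S)-2,4-dimethyl-3-oxo-2-[2-(trimethylsilyloxy)prop-2-en-1-yl]cyclohex-4-en-1-yl}-2-methylcyclopropane-1,1-dicarboxylate | C=C(O[Si](C)(C)C)C[C@]1(C)C(=O)C(C)=CC[C@H]1[C@]2(C)CC2(C(=O)OC)C(=O)OC | intermediate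
13 | silyl ketene acetal of 14, methyl 2-[methoxy(trimethylsilyloxy)methylidene]-3-(4α,8,10β-trimethyl-2,9-dioxo-5αH-decal-7-en-4β-yl)propanoate (not isolated) | COC(O[Si](C)(C)C)=C(C(=O)OC)C[C@@]1(C)CC(=O)C[C@]2(C)C(=O)C(C)=CC[C@@H]12 | intermediate
14 | dimethyl 2-[(4α,8,10β-trimethyl-2,9-dioxo-5αH-decal-7-en-4β-yl)methyl]malonate | COC(=O)C(C(=O)OC)C[C@@]1(C)CC(=O)C[C@]2(C)C(=O)C(C)=CC[C@@H]12 | intermediate
15 | methyl 3-(4α,8,10β-trimethyl-2,9-dioxo-5αH-decal-7-en-4β-yl)propanoate | COC(=O)CC[C@@]1(C)CC(=O)C[C@]2(C)C(=O)C(C)=CC[C@@H]12 | intermediate
16 | C2 tosylhydrazone of 15 (E/Z at C=N) | COC(=O)CC[C@@]1(C)CC(=NNS(=O)(=O)c3ccc(C)cc3)C[C@]2(C)C(=O)C(C)=CC[C@@H]12 | intermediate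
17 | N-(1,3,2-benzodioxaborol-2-yl) N′-tosyl hydrazine at C2, C2 epimers (not isolated) | COC(=O)CC[C@@]1(C)CC(N(B3Oc4ccccc4O3)NS(=O)(=O)c5ccc(C)cc5)C[C@]2(C)C(=O)C(C)=CC[C@@H]12 | intermediate
18 | methyl 3-(4α,8,10β-trimethyl-9-oxo-5αH-decal-7-en-4β-yl)propanoate | COC(=O)CC[C@@]1(C)CCC[C@]2(C)C(=O)C(C)=CC[C@@H]12 | intermediate
19 | 4β-(3-hydroxypropyl)-4α,8,10β-trimethyl-5αH-decal-7-en-9-ol, C9 epimers | OCCC[C@@]1(C)CCC[C@]2(C)C(O)C(C)=CC[C@@H]12 | intermediate
20 | 3-(4α,8,10β-trimethyl-9-oxo-5αH-decal-7-en-4β-yl)propanal | O=CCC[C@@]1(C)CCC[C@]2(C)C(=O)C(C)=CC[C@@H]12 | intermediate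
21 | 4α,8,10β-trimethyl-4β-(4-methylpent-3-en-1-yl)-5αH-decal-7-en-9-one | CC(C)=CCC[C@@]1(C)CCC[C@]2(C)C(=O)C(C)=CC[C@@H]12 | intermediate
22 | 4α,8,10β-trimethyl-9-methylidene-4β-(4-methylpent-3-en-1-yl)-5αH-decal-7-ene | CC(C)=CCC[C@@]1(C)CCC[C@]2(C)C(=C)C(C)=CC[C@@H]12 | intermediate
23 | methyl 3-bromo-4-methoxybenzoate | COC(=O)c1ccc(OC)c(Br)c1 | starting material
24 | 9-{[4α,8,10β-trimethyl-4β-(4-methylpent-3-en-1-yl)-5αH,9αH-decal-7-en-9β-yl]methyl}-9-borabicyclo[3.3.1]nonane (not isolated) | CC(C)=CCC[C@@]1(C)CCC[C@]2(C)[C@@H](CB3C4CCCC3CCC4)C(C)=CC[C@@H]12 | intermediate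
25 | jaspic acid methyl ester methyl ether | CC(C)=CCC[C@@]1(C)CCC[C@]2(C)[C@@H](Cc3cc(C(=O)OC)ccc3OC)C(C)=CC[C@@H]12 | intermediate
26 | jaspic acid | CC(C)=CCC[C@@]1(C)CCC[C@]2(C)[C@@H](Cc3cc(C(=O)O)ccc3O)C(C)=CC[C@@H]12 | target

## Step count and least certain steps

Total step count: 16. Longest linear sequence: 15 steps (1 to 26; step 4 is a one-step side branch).

**Step 7 (key step, new method).** The cyclopropane has no aryl or vinyl donor, so activation by Sc(OTf)3 may be too weak and loss of the silyl group back to 10 may win. With stronger activation the C4–C20 bond may ionise fully, followed by proton loss from C18 or C5 or by attack on both faces, which erodes the inversion. The C9 carbonyl oxygen may capture C4 in a five-membered closure. The zwitterion may also collapse by aldol-type closure of the malonate onto the silyloxocarbenium carbon (formal [3+2] annulation); that process is reversible on desilylation.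

Fallback with known chemistry: the same C3–C4 bond is formed by Lewis-acid opening of a 2,2-disubstituted epoxide at its tertiary carbon by the enol silane, as in the first ring closure of epoxy-olefin cyclisations. It sets out from 7. Epoxidation of the isopropenyl group (mCPBA, NaHCO3, CH2Cl2, 0 °C) and separation of the epimers gives epoxy diketone F1. Kinetic silylation as in step 6 gives epoxy enol silane F2. MeAlCl2 (CH2Cl2, −78 °C) should give, with inversion at C4, the 4β-hydroxymethyl dione F3. Dess–Martin oxidation gives neopentyl aldehyde F4. Horner–Wadsworth–Emmons reaction with trimethyl phosphonoacetate (NaH, THF) gives (E)-enoate F5. Hydrogenation of the disubstituted alkene over RhCl(PPh3)3 (H2, benzene) leaves the trisubstituted enone alkene and returns to the route at 15. C19 then comes from the epoxide methylene and C20–C21 from the phosphonate.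

**Step 5.** Facial selectivity of carbene transfer to the isopropenyl group is likely to be poor, and simple rotamer models do not agree on its sense, so the required epimer may be the minor one; reversible ylide formation at the two ketones may also lower the yield.

Fallback: the cyclopropane is built the other way round, by delivering C19 to an alkylidene malonate whose conformation is fixed by 1,3-allylic strain (C5–H eclipsing the cis ester), so that attack from the C6 side, away from quaternary C10, should give the configuration of 10. It sets out from 6. Ozonolysis of the isopropenyl group (O3, CH2Cl2/MeOH, −78 °C; Me2S) gives acetyl enone F6. Knoevenagel condensation with 8 (TiCl4, pyridine, THF) gives alkylidene malonate F7. Diazomethane (Et2O, 0 °C) adds to give 1-pyrazoline F8. Loss of N2 (toluene, 100 °C) gives cyclopropane alkyne F9. Hydration as in step 3 returns to the route at 10.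

**Step 10 (with step 9).** Chemoselectivity may be lost, either by partial condensation at C9 or by hydride delivery to the enone during the borane reduction.

Fallback: deoxygenation by a radical path. It sets out from 15. NaBH4 (MeOH/CH2Cl2, −78 °C) reduces only the saturated ketone to C2 alcohol F10. 1,1′-Thiocarbonyldiimidazole (DMAP, 1,2-dichloroethane, 60 °C) gives imidazolyl thiocarbamate F11. Barton–McCombie reduction (Bu3SnH, AIBN, toluene, 100 °C) returns to the route at 18.

**Step 14.** The C9 carbonyl is flanked by quaternary C10 and the C8 methyl, so methylene transfer may be slower than thermal decay of the titanium reagent and conversion may stall.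

Fallback: a two-stage Peterson olefination. It sets out from 21. Me3SiCH2Li with CeCl3 (THF, −78 °C) adds to the ketone to give β-hydroxysilane F12, and KH (THF) induces syn elimination and returns to the route at 22.

**Step 15.** Hydroboration of the hindered, conjugated exocyclic alkene may be slow and not fully α-selective. The β-branched alkylborane may transmetalate slowly, so that β-hydride elimination and protodeboronation compete.

Fallback: the borane is oxidised and the coupling is done through an organozinc. It sets out from 22. Hydroboration as before and oxidation (NaOH, H2O2) give primary alcohol F13, at which stage a C9 epimer can be removed. I2, PPh3 and imidazole give iodide F14. Zinc insertion (Zn, LiCl, THF) gives alkylzinc iodide F15. Negishi coupling with 23 (Pd(OAc)2, SPhos, THF) returns to the route at 25.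

## Further compounds

F1 | step 7 | epoxy diketone: 7 with the isopropenyl group as a 2-methyloxiran-2-yl group, epoxide carbon configured like the cyclopropane carbon of 10 | CC(=O)C[C@]1(C)C(=O)C(C)=CC[C@H]1[C@]2(C)CO2
F2 | step 7 | epoxy enol silane: trimethylsilyl enol ether of F1 at the terminal methyl | C=C(O[Si](C)(C)C)C[C@]1(C)C(=O)C(C)=CC[C@H]1[C@]2(C)CO2
F3 | step 7 | 4β-(hydroxymethyl)-4α,8,10β-trimethyl-5αH-decal-7-ene-2,9-dione | OC[C@@]1(C)CC(=O)C[C@]2(C)C(=O)C(C)=CC[C@@H]12
F4 | step 7 | 4α,8,10β-trimethyl-2,9-dioxo-5αH-decal-7-ene-4β-carbaldehyde | O=C[C@@]1(C)CC(=O)C[C@]2(C)C(=O)C(C)=CC[C@@H]12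
F5 | step 7 | methyl (E)-3-(4α,8,10β-trimethyl-2,9-dioxo-5αH-decal-7-en-4β-yl)prop-2-enoate | COC(=O)/C=C/[C@@]1(C)CC(=O)C[C@]2(C)C(=O)C(C)=CC[C@@H]12
F6 | step 5 | acetyl enone: 6 with the isopropenyl group cleaved to an acetyl group | C#CC[C@]1(C)C(=O)C(C)=CC[C@H]1C(C)=O
F7 | step 5 | alkylidene malonate: dimethyl 2-[1-(2,4-dimethyl-3-oxo-2-propargylcyclohex-4-en-1-yl)ethylidene]malonate | C#CC[C@]1(C)C(=O)C(C)=CC[C@H]1C(C)=C(C(=O)OC)C(=O)OC
F8 | step 5 | 1-pyrazoline: dimethyl 4-methyl-4-(2,4-dimethyl-3-oxo-2-propargylcyclohex-4-en-1-yl)-4,5-dihydro-3H-pyrazole-3,3-dicarboxylate | C#CC[C@]1(C)C(=O)C(C)=CC[C@H]1[C@]2(C)CN=NC2(C(=O)OC)C(=O)OC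
F9 | step 5 | cyclopropane alkyne: 10 with a propargyl group in place of the 2-oxopropyl group | C#CC[C@]1(C)C(=O)C(C)=CC[C@H]1[C@]2(C)CC2(C(=O)OC)C(=O)OC
F10 | step 10 | methyl 3-(2-hydroxy-4α,8,10β-trimethyl-9-oxo-5αH-decal-7-en-4β-yl)propanoate, C2 epimers | COC(=O)CC[C@@]1(C)CC(O)C[C@]2(C)C(=O)C(C)=CC[C@@H]12
F11 | step 10 | O-(C2) imidazole-1-carbothioate of F10 | COC(=O)CC[C@@]1(C)CC(OC(=S)n3ccnc3)C[C@]2(C)C(=O)C(C)=CC[C@@H]12
F12 | step 14 | 9-hydroxy-9-(trimethylsilylmethyl) adduct of 21, C9 epimers | CC(C)=CCC[C@@]1(C)CCC[C@]2(C)C(O)(C[Si](C)(C)C)C(C)=CC[C@@H]12
F13 | step 15 | [4α,8,10β-trimethyl-4β-(4-methylpent-3-en-1-yl)-5αH,9αH-decal-7-en-9β-yl]methanol | CC(C)=CCC[C@@]1(C)CCC[C@]2(C)[C@@H](CO)C(C)=CC[C@@H]12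
F14 | step 15 | 9β-(iodomethyl) analogue of F13 | CC(C)=CCC[C@@]1(C)CCC[C@]2(C)[C@@H](CI)C(C)=CC[C@@H]12
F15 | step 15 | alkylzinc iodide from F14 | CC(C)=CCC[C@@]1(C)CCC[C@]2(C)[C@@H](C[Zn]I)C(C)=CC[C@@H]12
A1 | alternative 1 | open-chain (E)-enal (E)-diene with C8 dioxolane, C9 stereocentre and arene | O=C/C(=C/CCC1(OCCO1)[C@H](Cc2cc(C(=O)OC)ccc2OC)/C(C)=C/C=C)CCC=C(C)C
A2 | alternative 1 | trans-fused 4α-formyl octalin C8 ketal | CC(C)=CCC[C@@]1(C=O)CC=C[C@]2(C)[C@@H](Cc3cc(C(=O)OC)ccc3OC)C4(OCCO4)CC[C@@H]12
A3 | alternative 2 | 2,6-dimethyl-1,4-benzoquinone | CC1=CC(=O)C=C(C)C1=O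
A4 | alternative 2 | (3Z)-4,8-dimethylnona-1,3,7-triene | C=C/C=C(/C)CCC=C(C)C
A5 | alternative 2 | cis-fused ene-dione cycloadduct | CC(C)=CCC[C@@]1(C)C=CC[C@]2(C)C(=O)C(C)=CC(=O)[C@H]12
A6 | alternative 3 | (Z)-derived epoxy polyene with the aryl methyl ether methyl ester | CC(C)=CCC[C@@]1(C)O[C@H]1CC/C(C)=C/CC/C(C)=C/Cc1cc(C(=O)OC)ccc1OC
A7 | alternative 3 | 3β-hydroxy jaspic acid methyl ester methyl ether | CC(C)=CCC[C@@]1(C)[C@@H](O)CC[C@]2(C)[C@@H](Cc3cc(C(=O)OC)ccc3OC)C(C)=CC[C@@H]12
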